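**Retrosynthetic overview**
1. Target ⇒ regioselective O-methylation (C–O) of the spiro vinylogous acid. This is the last step.
2. Ring B ⇒ the key disconnection is an allylic C–O bond. An enol oxygen of ring A is tied to the side-chain carbinol carbon to give a 2-alkenyl dihydropyran, and a [3,3] shift trades that C–O bond for the C6–C7 bond.
3. This relay puts the side chain at C-8. A direct Diels–Alder reaction with myrcene is para-selective and would put it at C-9.
4. Allylic alcohol ⇒ chiral lactol + 2-lithio-1-alkene from 6-methylhept-5-en-2-one. Lactol ⇒ iminium-catalysed Michael addition of methylfilicinic acid to (E)-4-methylpent-2-enal, which sets C-11.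
5. Ring order: ring A (dearomatising C-methylation of 2-methylphloroglucinol) → temporary pyran ring (C–O) → ring B by ring contraction.

Assumption: enolisable triketones are drawn as one tautomer each; the lactol (anomers) and the allylic alcohol (carbinol epimers) are carried on as mixtures because those centres are erased later.

**Step 1**
Reactants: 1 2-methylbenzene-1,3,5-triol (2-methylphloroglucinol); 2 iodomethane
Product: 3 3,5-dihydroxy-2,4,4-trimethylcyclohexa-2,5-dien-1-one (methylfilicinic acid)
Conditions: NaOMe (3.0 equiv), MeI (2.1 equiv), MeOH, 0 °C to rt, 16 h; then 1 M HCl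
Reagents that add atoms: iodomethane, CI
Why: Dearomatising C-methylation of a phloroglucinol phenolate, in which the soft iodide is attacked at ring carbon, the carbon already bearing methyl is the most nucleophilic, and either order of the two methylations gives the same 2,2,4-trimethyl triketone; no stereocentre is formed.

**Step 2**
Reactants: 3 methylfilicinic acid; 4 (2E)-4-methylpent-2-enal
Product: 5 (4S)-2,7-dihydroxy-6,8,8-trimethyl-4-(propan-2-yl)-2,3,4,8-tetrahydro-5H-chromen-5-one (lactol; both anomers)
Conditions: (S)-2-[diphenyl(trimethylsilyloxy)methyl]pyrrolidine (10 mol %), CH2Cl2, 0 °C to rt, 24 h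
Reagents that add atoms: none
Why: Iminium-catalysed asymmetric Michael addition followed by hemiacetalisation, in which the bulky silyl ether arm shields one face of the E-iminium ion so that the unsubstituted ring carbon of 3 adds to the open face and sets C-4 (later C-11) as S, and the neighbouring enol oxygen then traps the aldehyde as the lactol.

**Step 3**
Reactants: 6 6-methylhept-5-en-2-one; 7 2,4,6-tri(propan-2-yl)benzenesulfonohydrazide
Product: 8 N'-[(2E)-6-methylhept-5-en-2-ylidene]-2,4,6-tri(propan-2-yl)benzenesulfonohydrazide
Conditions: MeOH, cat. HCl, rt, 2 h; crystallise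
Reagents that add atoms: none
Why: Acid-catalysed hydrazone condensation gives the crystalline E-hydrazone, whose N–H lies syn to the methyl group and steers the later deprotonation to CH3, while the hindered aryl group prevents ortho-lithiation.

**Step 4**
Reactants: 8 sulfonylhydrazone; 5 lactol
Product: 11 3,5-dihydroxy-2-[(3S,5RS)-5-hydroxy-2,10-dimethyl-6-methylideneundec-9-en-3-yl]-4,4,6-trimethylcyclohexa-2,5-dien-1-one, via alkenyllithium 9 (not isolated), via ring-opened dianion 10 (not isolated)
Conditions: 8 (1.3 equiv), n-BuLi (2.05 equiv per 8), THF, −78 to 0 °C, re-cool to −78 °C; add 5 pre-treated with NaH (2.1 equiv), THF, 0 °C; −78 to −20 °C; aq NH4Cl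
Reagents that add atoms: none
Why: Shapiro reaction followed by 1,2-addition, in which double deprotonation of 8 and loss of sulfinate and N2 give the 2-lithio-1-alkene 9, which adds to the aldehyde unmasked when NaH opens 5 to dianion 10; the two enolate charges of 10 shield the ring carbonyls and make the triketone too poor a leaving group for retro-Michael loss, so the side-chain C-3 stays S, while the new carbinol centre forms about 1:1 and is erased in step 5.

**Step 5**
Reactants: 11 allylic alcohol (both carbinol epimers)
Product: 14 (6R,11S)-3-hydroxy-2,4,4-trimethyl-8-(4-methylpent-3-en-1-yl)-11-(propan-2-yl)spiro[5.5]undeca-2,8-diene-1,5-dione, via resting pyran 12 (not isolated), via reactive pyran 13 (not isolated)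
Conditions: Re2O7 (5 mol %), 4 Å molecular sieves, toluene, rt, 2 h; then 110 °C, 16 h
Reagents that add atoms: none
Why: Proposed new method: an oxygen-shuttle ring contraction in which Re2O7 (through perrhenate esters and perrhenic acid) ionises the 2-alkyl allylic alcohol reversibly, so that an enol oxygen of the triketone closes a six-membered allylic C–O bond with loss of water; because the triketone enolate leaves about as well as a carboxylate, this C–O bond keeps re-ionising, so both carbinol epimers and both flanking enol oxygens equilibrate to the trans pyrans (12 bonded through the oxygen next to CMe2, 13 through the oxygen next to C-Me, each with a pseudo-axial isopropyl and a pseudo-equatorial alkenyl group); on heating only 13 can reach the boat Claisen transition state, since in 12 the methylpentenyl chain on the central allyl carbon would eclipse a methyl of CMe2, and in the cis pyrans the isopropyl group would be pushed into the ring plane against a C=O (allylic 1,3-strain); suprafacial transfer of the CH2 terminus from C-2 (S) of 13 to the face of C-4a anti to isopropyl sets C-6 as R, keeps C-11 as S, erases C-2 and places the chain at C-8; the closest known reaction types are the perrhenate-catalysed dehydrative cyclisation of allylic alcohols to 2-alkenyl tetrahydropyrans under thermodynamic control, the thermal Claisen ring contraction of 2-alkenyl-3,4-dihydro-2H-pyrans to cyclohexenes, and the O-allylation/Claisen chirality relay on phenols, none of which, to my knowledge, has been run on a cyclic beta-triketone or used to set a spiro quaternary centre.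

**Step 6**
Reactants: 14 spiro vinylogous acid; 15 (diazomethyl)trimethylsilane
Product: 16 (6R,11S)-3-methoxy-2,4,4-trimethyl-8-(4-methylpent-3-en-1-yl)-11-(propan-2-yl)spiro[5.5]undeca-2,8-diene-1,5-dione (target)
Conditions: Me3SiCHN2 (1.2 equiv), toluene/MeOH 4:1, 0 °C, 30 min
Reagents that add atoms: (diazomethyl)trimethylsilane, C[Si](C)(C)C=[N+]=[N-]
Why: O-methylation of a vinylogous acid by a diazoalkane (proton transfer, then SN2 on the methyldiazonium ion) is expected at the C-3 oxygen, flanked only by CMe2 and C-Me, rather than at the C-1 oxygen, which is buried between the spiro centre and the cis isopropyl group; no stereocentre is touched.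

**Compound list**
1 | 2-methylbenzene-1,3,5-triol | Cc1c(O)cc(O)cc1O | starting material
2 | iodomethane | CI | starting material
3 | 3,5-dihydroxy-2,4,4-trimethylcyclohexa-2,5-dien-1-one | O=C1C(C)=C(O)C(C)(C)C(O)=C1 | intermediate
4 | (2E)-4-methylpent-2-enal | CC(C)/C=C/C=O | starting material
5 | (4S)-2,7-dihydroxy-6,8,8-trimethyl-4-(propan-2-yl)-2,3,4,8-tetrahydro-5H-chromen-5-one | O=C1C(C)=C(O)C(C)(C)C2=C1[C@H](C(C)C)CC(O)O2 | intermediate
6 | 6-methylhept-5-en-2-one | CC(=O)CCC=C(C)C | starting material
7 | 2,4,6-tri(propan-2-yl)benzenesulfonohydrazide | NNS(=O)(=O)c1c(C(C)C)cc(C(C)C)cc1C(C)C | starting material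
8 | N'-[(2E)-6-methylhept-5-en-2-ylidene]-2,4,6-tri(propan-2-yl)benzenesulfonohydrazide | C/C(CCC=C(C)C)=N\NS(=O)(=O)c1c(C(C)C)cc(C(C)C)cc1C(C)C | intermediate
9 | (6-methylhepta-1,5-dien-2-yl)lithium | [Li]C(=C)CCC=C(C)C | intermediate
10 | disodium salt of (3S)-3-(2,4-dihydroxy-3,3,5-trimethyl-6-oxocyclohexa-1,4-dien-1-yl)-4-methylpentanal | [Na+].[Na+].O=CC[C@@H](C(C)C)C1=C([O-])C(C)(C)C([O-])=C(C)C1=O | intermediate
11 | 3,5-dihydroxy-2-[(3S,5RS)-5-hydroxy-2,10-dimethyl-6-methylideneundec-9-en-3-yl]-4,4,6-trimethylcyclohexa-2,5-dien-1-one | O=C1C(C)=C(O)C(C)(C)C(O)=C1[C@H](C(C)C)CC(O)C(=C)CCC=C(C)C | intermediate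
12 | (2S,4S)-7-hydroxy-6,8,8-trimethyl-2-(6-methylhepta-1,5-dien-2-yl)-4-(propan-2-yl)-2,3,4,8-tetrahydro-5H-chromen-5-one | O=C1C(C)=C(O)C(C)(C)C2=C1[C@H](C(C)C)C[C@@H](C(=C)CCC=C(C)C)O2 | intermediate
13 | (2S,4S)-7-hydroxy-6,6,8-trimethyl-2-(6-methylhepta-1,5-dien-2-yl)-4-(propan-2-yl)-2,3,4,6-tetrahydro-5H-chromen-5-one | O=C1C(C)(C)C(O)=C(C)C2=C1[C@H](C(C)C)C[C@@H](C(=C)CCC=C(C)C)O2 | intermediate
14 | (6R,11S)-3-hydroxy-2,4,4-trimethyl-8-(4-methylpent-3-en-1-yl)-11-(propan-2-yl)spiro[5.5]undeca-2,8-diene-1,5-dione | OC1=C(C)C(=O)[C@]2(CC(CCC=C(C)C)=CC[C@H]2C(C)C)C(=O)C1(C)C | intermediate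
15 | (diazomethyl)trimethylsilane | C[Si](C)(C)C=[N+]=[N-] | starting material
16 | (6R,11S)-3-methoxy-2,4,4-trimethyl-8-(4-methylpent-3-en-1-yl)-11-(propan-2-yl)spiro[5.5]undeca-2,8-diene-1,5-dione | COC1=C(C)C(=O)[C@]2(CC(CCC=C(C)C)=CC[C@H]2C(C)C)C(=O)C1(C)C | target

**Total step count:** 6. **Longest linear sequence:** 5 (steps 1, 2, 4, 5, 6).

**Steps most likely to fail**

Step 5 (the new step) is the largest risk. The allyl cation could be captured by the methyl-bearing enol carbon to give a bicyclo[3.3.1]nonane. It could also lose a proton to give a triene, or 12 could fail to drain through 13. The fallback uses known chemistry, sets out from 11 and comes back at 14. It gives up the oxygen relay and closes ring B by a direct carbon–carbon bond. Compound 11 is peracetylated (Ac2O, pyridine, DMAP) and the labile enol acetates are cleaved with K2CO3/MeOH, which leaves the allylic acetate F1. Pd(PPh3)4 (5 mol %) and K2CO3 in THF at 60 °C then effect an intramolecular Tsuji–Trost allylic alkylation. The side-chain-bearing ring carbon attacks the unsubstituted CH2 terminus of the π-allyl unit and gives 14. The C-6 epimers are separated on silica.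

Step 4 is the second risk. The poorly soluble dianion 10 may react sluggishly, or its aldehyde may be enolised by the basic alkenyllithium. The fallback sets out from 6 and 5 and comes back at 11, and it replaces the organolithium by a non-basic organochromium reagent. Kinetic enolisation of 6 (LDA, THF, −78 °C) and trapping with PhNTf2 gives 6-methylhepta-1,5-dien-2-yl trifluoromethanesulfonate F2. This is coupled with the aldehyde tautomer of 5 under Nozaki–Hiyama–Kishi conditions (CrCl2, 1 mol % NiCl2, DMF, rt) to give 11.

Step 1 is the third risk. Under- and over-methylation (the dimethyl, aromatic 2,4,6-trimethyl and tetramethyl products) can erode the yield of 3. The fallback sets out from 1 and comes back at 3, and it blocks the third ring carbon first. Friedel–Crafts acetylation of 1 (Ac2O, BF3·OEt2) gives 1-(2,4,6-trihydroxy-3-methylphenyl)ethan-1-one F3. With the third ring carbon blocked, NaOMe/MeI (2 equiv) is steered to the CMe2/C-Me pattern and gives 2-acetyl-3,5-dihydroxy-4,6,6-trimethylcyclohexa-2,4-dien-1-one F4. Refluxing 6 M HCl removes the acetyl group by retro-Claisen cleavage and gives 3.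

**Further compounds**
F1 | step 5 | (9S)-9-(2,6-dihydroxy-3,3,5-trimethyl-4-oxocyclohexa-1,5-dien-1-yl)-2,10-dimethyl-6-methylideneundec-2-en-7-yl acetate (both carbinol epimers) | O=C1C(C)=C(O)C(C)(C)C(O)=C1[C@H](C(C)C)CC(OC(C)=O)C(=C)CCC=C(C)C
F2 | step 4 | 6-methylhepta-1,5-dien-2-yl trifluoromethanesulfonate | C=C(OS(=O)(=O)C(F)(F)F)CCC=C(C)C
F3 | step 1 | 1-(2,4,6-trihydroxy-3-methylphenyl)ethan-1-one | CC(=O)c1c(O)cc(O)c(C)c1O
F4 | step 1 | 2-acetyl-3,5-dihydroxy-4,6,6-trimethylcyclohexa-2,4-dien-1-one | CC(=O)C1=C(O)C(C)=C(O)C(C)(C)C1=O
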